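## Retrosynthetic overview

1. Target ⇒ C4-iodo ether ⇒ 4-hydroxycyclohexene: the oxygen bridge (second ring, formed last) closes by transannular iodoetherification of C6–OH onto C3=C4, then C–I reduction.
2. CHBr–CMe2Cl ⇐ side-chain (R)-epoxide: bromide opening with inversion, then tertiary OH → Cl through the bromonium ion, done before the ether closure.
3. C3=C4 ⇐ C3 ketone (enol triflate reduction). The ketone is a three-fragment union on a cyclohexenone: O-directed conjugate addition of the hydroxypentenyl Grignard at C1, then enolate alkylation at C2 with an epoxy iodide.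
4. The cyclohexenone (first ring) closes by intramolecular aldol condensation of an ethyl-keto α-hydroxy-aldehyde derived from (R)-linalool, which supplies C6.
5. The Grignard precursor also comes from (R)-linalool (vinyl → CH2CH2Br, prenyl arm → new vinyl); the epoxy iodide comes from cyclopropyl methyl ketone via Shi epoxidation.

Ring labels used below: C1 (bears the pentenol chain), C2 (quaternary, Me + halogenated chain), C3 (CH–O), C4, C5, C6 (C(Me)–O).

Assumption: commercial (R)-(−)-linalool is taken as ≥97% ee, and the D-fructose-derived Shi ketone is a purchased catalyst.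

## Route

### Cyclohexenone core

**Step 1**
Reactants: 1, (R)-(−)-linalool [(3R)-3,7-dimethylocta-1,6-dien-3-ol]
Product: 2, (5R)-5-methyl-5-vinyltetrahydrofuran-2-ol (lactol of (4R)-4-hydroxy-4-methylhex-5-enal, anomer mixture)
Conditions: O3 (1.0 equiv, Sudan Red end-point), CH2Cl2/MeOH, −78 °C; Me2S
Reagents that add atoms: ozone, [O-][O+]=O
Why: Chemoselective ozonolysis: the electron-rich trisubstituted olefin is cleaved much faster than the vinyl group next to the carbinol, and the carbinol centre is untouched.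

**Step 2**
Reactants: 2
Product: 3, (3R)-3-methyloct-1-ene-3,6-diol (C6 epimers)
Conditions: EtMgBr (3 equiv), THF, 0 °C → rt
Reagents that add atoms: ethylmagnesium bromide, CC[Mg]Br
Why: Grignard addition to the open hydroxy-aldehyde form of the lactol; the new carbinol centre is irrelevant because it is oxidised next.

**Step 3**
Reactants: 3
Product: 4, (6R)-6-hydroxy-6-methyloct-7-en-3-one
Conditions: Dess–Martin periodinane, NaHCO3, CH2Cl2, 0 °C
Reagents that add atoms: none
Why: Dess–Martin oxidation touches only the secondary alcohol; the tertiary allylic alcohol cannot be oxidised and, without Cr(VI), does not transpose.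

**Step 4**
Reactants: 4
Product: 5, (2R)-2-hydroxy-2-methyl-5-oxoheptanal (used crude)
Conditions: O3, CH2Cl2, −78 °C; PPh3
Reagents that add atoms: ozone, [O-][O+]=O
Why: Ozonolysis of the remaining vinyl group gives an α-hydroxy aldehyde that has no α-hydrogen and so cannot epimerise.

**Step 5**
Reactants: 5
Product: 6, (4R)-4-hydroxy-2,4-dimethylcyclohex-2-en-1-one
Conditions: piperidine (0.3 equiv), AcOH (0.3 equiv), CH2Cl2, 0 °C → rt
Reagents that add atoms: none
Why: Intramolecular aldol condensation (6-enolendo, iminium-activated aldehyde): only the ethyl-side α-carbon can reach the aldehyde through a six-membered transition state, and E1cB dehydration gives the enone with the linalool-derived C6 centre intact.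

### Hydroxypentenyl (C1 side-chain) fragment

**Step 6**
Reactants: 1, (R)-(−)-linalool
Product: 7, (3R)-3,7-dimethyloct-6-ene-1,3-diol
Conditions: 9-BBN (2.2 equiv), THF, 0 °C → rt; NaOH, H2O2
Reagents that add atoms: hydrogen peroxide, OO
Why: Hydroboration–oxidation: 9-BBN reacts only with the monosubstituted olefin, anti-Markovnikov, leaving the trisubstituted olefin and the stereocentre alone.

**Step 7**
Reactants: 7
Product: 8, (3R)-1-bromo-3,7-dimethyloct-6-en-3-ol
Conditions: CBr4, PPh3, 2,6-lutidine, CH2Cl2, 0 °C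
Reagents that add atoms: carbon tetrabromide, BrC(Br)(Br)Br
Why: Appel bromination is selective for the primary alcohol; the tertiary alcohol does not react.

**Step 8**
Reactants: 8
Product: 9, (3R)-1-bromo-3,7-dimethyl-3-(triethylsilyloxy)oct-6-ene
Conditions: TESOTf, 2,6-lutidine, CH2Cl2, −78 → 0 °C
Reagents that add atoms: triethylsilyl triflate, CC[Si](CC)(CC)OS(=O)(=O)C(F)(F)F
Why: Silyl triflate silylation protects the hindered tertiary alcohol for the organometallic, basic and SOCl2 steps ahead.

**Step 9**
Reactants: 9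
Product: 10, (4R)-6-bromo-4-methyl-4-(triethylsilyloxy)hexanoic acid
Conditions: RuCl3·xH2O (3 mol %), NaIO4 (4 equiv), MeCN/EtOAc/H2O, 0 °C → rt
Reagents that add atoms: sodium periodate, [Na+].[O-]I(=O)(=O)=O; water, O
Why: RuO4 oxidative cleavage of the only olefin goes directly to the carboxylic acid (acetone is lost); the bromide and silyl ether are inert.

**Step 10**
Reactants: 10
Product: 11, (3S)-5-bromo-3-methyl-3-(triethylsilyloxy)pent-1-ene
Conditions: Pb(OAc)4 (1.3 equiv), Cu(OAc)2 (0.2 equiv), pyridine, PhH, 80 °C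
Reagents that add atoms: none
Why: Kochi oxidative decarboxylation: the primary radical is oxidised by Cu(II) to the terminal alkene, so the former prenyl arm becomes the vinyl group and the unchanged carbinol centre now has the (S) arrangement needed in the target.

### Epoxy iodide (C2 side-chain) fragment

**Step 11**
Reactants: 12, cyclopropyl methyl ketone
Product: 13, 2-cyclopropylpropan-2-ol
Conditions: MeMgBr, Et2O, 0 °C
Reagents that add atoms: methylmagnesium bromide, C[Mg]Br
Why: Simple Grignard addition to a ketone.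

**Step 12**
Reactants: 13
Product: 14, 5-bromo-2-methylpent-2-ene
Conditions: 48% aq HBr, 0 °C
Reagents that add atoms: hydrogen bromide, Br
Why: Julia cyclopropylcarbinyl → homoallyl rearrangement: the cyclopropylcarbinyl cation is opened by bromide to the trisubstituted olefin.

**Step 13**
Reactants: 14
Product: 15, (3R)-3-(2-bromoethyl)-2,2-dimethyloxirane
Conditions: D-fructose-derived Shi ketone (0.3 equiv), Oxone, K2CO3, Bu4NHSO4, MeCN/DMM/aq borate buffer, 0 °C
Reagents that add atoms: Oxone (potassium peroxymonosulfate), [K+].[O-]S(=O)(=O)OO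
Why: Shi asymmetric epoxidation (chiral dioxirane, spiro transition state) of a trisubstituted olefin sets the (R) epoxide centre that later becomes the C–Br carbon.

**Step 14**
Reactants: 15
Product: 16, (3R)-3-(2-iodoethyl)-2,2-dimethyloxirane
Conditions: NaI, NaHCO3, acetone, 40 °C
Reagents that add atoms: sodium iodide, [Na+].[I-]
Why: Finkelstein exchange at the primary carbon gives the more reactive alkylating agent; the epoxide is untouched under neutral conditions.

### Fragment union and endgame

**Step 15**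
Reactants: 6, (4R)-4-hydroxy-2,4-dimethylcyclohex-2-en-1-one; 11, (3S)-5-bromo-3-methyl-3-(triethylsilyloxy)pent-1-ene
Product: 17, triethyl{[(3S)-5-[(1S,6R)-2,6-dimethyl-3,6-bis(trimethylsilyloxy)cyclohex-2-en-1-yl]-3-methylpent-1-en-3-yl]oxy}silane (chain at C1 cis to the C6 oxygen)
Conditions: 6 + t-BuMgCl (1.0 equiv), THF, −78 °C; Grignard from 11 (Mg, THF; 1.5 equiv), −78 → 0 °C; then TMSCl, Et3N, HMPA, −78 °C → rt
Reagents that add atoms: chlorotrimethylsilane, C[Si](C)(C)Cl
Why: Alkoxide-directed (4-oxido) conjugate addition: the C6 magnesium alkoxide binds the Grignard and delivers the chain to C1 on its own face (C1 = S, cis to C6–O), and TMSCl traps the C2=C3 enolate regiospecifically.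

**Step 16**
Reactants: 17; 16, (3R)-3-(2-iodoethyl)-2,2-dimethyloxirane
Product: 18, (2S,3S,4R)-2-{2-[(2R)-3,3-dimethyloxiran-2-yl]ethyl}-2,4-dimethyl-3-[(3S)-3-methyl-3-(triethylsilyloxy)pent-4-en-1-yl]-4-(trimethylsilyloxy)cyclohexan-1-one
Conditions: MeLi (1.05 equiv), THF, 0 °C; HMPA, then 16 (2.5 equiv), −40 °C → rt
Reagents that add atoms: none (MeLi only unmasks the lithium enolate)
Why: Alkylation of a regiodefined lithium enolate: the electrophile enters C2 anti to the adjacent pseudoaxial C1 chain, so the C2 methyl ends cis and the new chain trans to the C1 chain (C2 = S).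

**Step 17**
Reactants: 18
Product: 19, (4R,5S,6S)-6-{2-[(2R)-3,3-dimethyloxiran-2-yl]ethyl}-4,6-dimethyl-5-[(3S)-3-methyl-3-(triethylsilyloxy)pent-4-en-1-yl]-4-(trimethylsilyloxy)cyclohex-1-en-1-yl triflate
Conditions: KHMDS (1.2 equiv), THF, −78 °C; Comins' reagent, −78 → −40 °C
Reagents that add atoms: Comins' reagent, O=S(=O)(N(c1ccc(Cl)cn1)S(=O)(=O)C(F)(F)F)C(F)(F)F
Why: Kinetic enolisation can only go toward C4 because C2 is quaternary, and O-triflation fixes the C3=C4 position.

**Step 18**
Reactants: 19
Product: 20, {[(1R,5R,6S)-5-{2-[(2R)-3,3-dimethyloxiran-2-yl]ethyl}-1,5-dimethyl-6-[(3S)-3-methyl-3-(triethylsilyloxy)pent-4-en-1-yl]cyclohex-3-en-1-yl]oxy}trimethylsilane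
Conditions: Pd(PPh3)4 (5 mol %), LiCl, Bu3SnH (1.5 equiv), THF, 50 °C
Reagents that add atoms: none
Why: Pd-catalysed hydride reduction of the enol triflate under neutral conditions gives the C3=C4 olefin; epoxide, vinyl group and silyl ethers are inert.

**Step 19**
Reactants: 20
Product: 21, (3S)-3-bromo-5-[(1R,5R,6S)-1,5-dimethyl-6-[(3S)-3-methyl-3-(triethylsilyloxy)pent-4-en-1-yl]-5-(trimethylsilyloxy)cyclohex-2-en-1-yl]-2-methylpentan-2-ol
Conditions: Li2NiBr4 (0.4 M in THF, 2 equiv), THF, 0 °C → rt
Reagents that add atoms: dilithium tetrabromonickelate, [Li+].[Li+].Br[Ni-2](Br)(Br)Br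
Why: SN2 opening of the trisubstituted epoxide by bromide at the less substituted carbon with inversion turns the (R)-epoxide into the (S)-bromide; any regioisomeric bromohydrin funnels through the same bromonium ion in step 20.

**Step 20**
Reactants: 21
Product: 22, {[(1R,5R,6S)-5-[(3S)-3-bromo-4-chloro-4-methylpentyl]-1,5-dimethyl-6-[(3S)-3-methyl-3-(triethylsilyloxy)pent-4-en-1-yl]cyclohex-3-en-1-yl]oxy}trimethylsilane
Conditions: SOCl2 (1.5 equiv), 2,6-di-tert-butyl-4-methylpyridine, CH2Cl2, −40 → 0 °C
Reagents that add atoms: thionyl chloride, O=S(Cl)Cl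
Why: The tertiary chlorosulfite ionises with anchimeric assistance from the neighbouring bromine, and chloride opens the bromonium ion at the tertiary carbon, so the C–Br centre keeps its (S) configuration; the only free hydroxyl in the molecule is the one being replaced.

**Step 21**
Reactants: 22
Product: 23, (1R,5R,6S)-5-[(3S)-3-bromo-4-chloro-4-methylpentyl]-6-[(3S)-3-hydroxy-3-methylpent-4-en-1-yl]-1,5-dimethylcyclohex-3-en-1-ol
Conditions: HF·pyridine, pyridine, THF, 0 °C → rt
Reagents that add atoms: none
Why: Buffered acidic fluoride removes both the TMS and TES ethers without base, so the secondary bromide and tertiary chloride are not eliminated.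

**Step 22**
Reactants: 23
Product: 24, (3S)-5-[(1R,2S,3S,4R,5R)-3-[(3S)-3-bromo-4-chloro-4-methylpentyl]-5-iodo-1,3-dimethyl-7-oxabicyclo[2.2.1]heptan-2-yl]-3-methylpent-1-en-3-ol (iodine endo)
Conditions: NIS (1.3 equiv), NaHCO3, MeCN, −20 → 0 °C, dark
Reagents that add atoms: N-iodosuccinimide, O=C1CCC(=O)N1I
Why: Transannular iodoetherification (anti addition): the C6 hydroxyl can reach only C3 and only from its own face, which sets C3 and closes the 7-oxabicyclo[2.2.1]heptane, while the deactivated, hindered vinyl group and the halogenated chain do not compete.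

**Step 23**
Reactants: 24
Product: 25, (3S)-5-[(1R,2S,3S,4S)-3-[(3S)-3-bromo-4-chloro-4-methylpentyl]-1,3-dimethyl-7-oxabicyclo[2.2.1]heptan-2-yl]-3-methylpent-1-en-3-ol
Conditions: Bu3SnH (1.05 equiv), Et3B (0.2 equiv)/air, PhMe, −20 → 0 °C
Reagents that add atoms: none
Why: Radical deiodination: iodine abstraction by Bu3Sn• is roughly 100 times faster than bromine abstraction from the secondary bromide and far faster than from the tertiary chloride, so one equivalent at low temperature removes only iodine and no stereocentre is touched.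

## Compound list

1 | (R)-(−)-linalool | C=C[C@](C)(O)CCC=C(C)C | starting material
2 | (5R)-5-methyl-5-vinyltetrahydrofuran-2-ol | C=C[C@@]1(C)CCC(O)O1 | intermediate
3 | (3R)-3-methyloct-1-ene-3,6-diol | C=C[C@](C)(O)CCC(O)CC | intermediate
4 | (6R)-6-hydroxy-6-methyloct-7-en-3-one | C=C[C@](C)(O)CCC(=O)CC | intermediate
5 | (2R)-2-hydroxy-2-methyl-5-oxoheptanal | O=C[C@](C)(O)CCC(=O)CC | intermediate
6 | (4R)-4-hydroxy-2,4-dimethylcyclohex-2-en-1-one | CC1=C[C@](C)(O)CCC1=O | intermediate
7 | (3R)-3,7-dimethyloct-6-ene-1,3-diol | OCC[C@](C)(O)CCC=C(C)C | intermediate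
8 | (3R)-1-bromo-3,7-dimethyloct-6-en-3-ol | BrCC[C@](C)(O)CCC=C(C)C | intermediate
9 | (3R)-1-bromo-3,7-dimethyl-3-(triethylsilyloxy)oct-6-ene | BrCC[C@](C)(O[Si](CC)(CC)CC)CCC=C(C)C | intermediate
10 | (4R)-6-bromo-4-methyl-4-(triethylsilyloxy)hexanoic acid | BrCC[C@](C)(O[Si](CC)(CC)CC)CCC(=O)O | intermediate
11 | (3S)-5-bromo-3-methyl-3-(triethylsilyloxy)pent-1-ene | C=C[C@@](C)(O[Si](CC)(CC)CC)CCBr | intermediate
12 | cyclopropyl methyl ketone | CC(=O)C1CC1 | starting material
13 | 2-cyclopropylpropan-2-ol | CC(C)(O)C1CC1 | intermediate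
14 | 5-bromo-2-methylpent-2-ene | CC(C)=CCCBr | intermediate
15 | (3R)-3-(2-bromoethyl)-2,2-dimethyloxirane | BrCC[C@H]1OC1(C)C | intermediate
16 | (3R)-3-(2-iodoethyl)-2,2-dimethyloxirane | ICC[C@H]1OC1(C)C | intermediate
17 | bis-TMS silyl enol ether (C1 chain cis to C6–O) | C=C[C@@](C)(O[Si](CC)(CC)CC)CC[C@H]1C(C)=C(O[Si](C)(C)C)CC[C@@]1(C)O[Si](C)(C)C | intermediate
18 | (2S,3S,4R)-2,2,3,4-substituted cyclohexanone with epoxy chain | C=C[C@@](C)(O[Si](CC)(CC)CC)CC[C@H]1[C@](C)(CC[C@H]2OC2(C)C)C(=O)CC[C@@]1(C)O[Si](C)(C)C | intermediate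
19 | (4R,5S,6S)-cyclohexenyl triflate | C=C[C@@](C)(O[Si](CC)(CC)CC)CC[C@H]1[C@](C)(CC[C@H]2OC2(C)C)C(OS(=O)(=O)C(F)(F)F)=CC[C@@]1(C)O[Si](C)(C)C | intermediate
20 | (1R,5R,6S)-cyclohex-3-enyl TMS ether with epoxy chain | C=C[C@@](C)(O[Si](CC)(CC)CC)CC[C@H]1[C@](C)(CC[C@H]2OC2(C)C)C=CC[C@@]1(C)O[Si](C)(C)C | intermediate
21 | (S)-bromohydrin, bis-silyl ether | C=C[C@@](C)(O[Si](CC)(CC)CC)CC[C@H]1[C@](C)(CC[C@H](Br)C(C)(C)O)C=CC[C@@]1(C)O[Si](C)(C)C | intermediate
22 | (S)-bromochloride, bis-silyl ether | C=C[C@@](C)(O[Si](CC)(CC)CC)CC[C@H]1[C@](C)(CC[C@H](Br)C(C)(C)Cl)C=CC[C@@]1(C)O[Si](C)(C)C | intermediate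
23 | (1R,5R,6S)-5-[(3S)-3-bromo-4-chloro-4-methylpentyl]-6-[(3S)-3-hydroxy-3-methylpent-4-en-1-yl]-1,5-dimethylcyclohex-3-en-1-ol | C=C[C@@](C)(O)CC[C@H]1[C@](C)(CC[C@H](Br)C(C)(C)Cl)C=CC[C@@]1(C)O | intermediate
24 | 5-endo-iodo-7-oxabicyclo[2.2.1]heptane (1R,2S,3S,4R,5R) | C=C[C@@](C)(O)CC[C@H]1[C@](C)(CC[C@H](Br)C(C)(C)Cl)[C@@H]2[C@H](I)C[C@@]1(C)O2 | intermediate
25 | (3S)-5-[(1R,2S,3S,4S)-3-[(3S)-3-bromo-4-chloro-4-methylpentyl]-1,3-dimethyl-7-oxabicyclo[2.2.1]heptan-2-yl]-3-methylpent-1-en-3-ol | C=C[C@@](C)(O)CC[C@H]1[C@](C)(CC[C@H](Br)C(C)(C)Cl)[C@@H]2CC[C@@]1(C)O2 | target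

## Step count and risks

Total steps: 23.
Longest linear sequence: 14 (steps 1–5 then 15–23; the arm through steps 6–10 is equally long; the epoxy iodide arm is 12). 14/23 = 0.61.

Steps most likely to fail:

1. **Step 16** (hindered C2 enolate with an unactivated primary iodide: slow alkylation, E2 or O-alkylation). Fallback: build the chain linearly instead of by fragment alkylation. Add the same enolate to methyl acrylate (Michael), then DIBAL-H to the aldehyde, Wittig with Ph3P=CMe2, and Shi epoxidation after step 18.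

2. **Step 15** (site and facial selectivity of the O-directed Grignard addition to an α-methyl enone). Fallback: use steric control and close the ether from the other side.
   - Add the chain anti to the OTBS group of the TBS ether of ent-6 (made from (S)-linalool) with CuBr·SMe2/TMSCl.
   - Alkylate as before, then reduce the C3 ketone with NaBH4 to the alcohol cis to the C2 methyl.
   - Dehydrate C6 to the C5=C6 olefin and cyclise the C3 hydroxyl onto C6 (Hg(II) or iodoetherification).

3. **Step 20** (tertiary alcohol → chloride: E1 elimination or halogen scrambling). Fallback: install chlorine first. Open epoxide 20 at the tertiary carbon with chloride (Markovnikov, e.g. pyridinium chloride or TMSCl/cat. PPh3), then convert the secondary alcohol to the bromide with inversion (Tf2O/2,6-lutidine, then Bu4NBr). The same (R)-epoxide still leads to the (S)-bromide.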